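**Assumptions (one line each):**
- The SMILES fixes C1 as (R) by CIP (C2 > C6 > CH2-farnesyl > CH3). The enol drawn is taken as the representative tautomer of the β-diketone, and the farnesyl group is (2E,6E).
- In the Seebach dioxanone, both alkylations are assumed to enter trans to the 6-methyl group, so the first-added group ends up cis to it.

**Retrosynthetic overview**
1. Target 17 comes from its tert-butyl ester 16 by TFA. Ester 16 comes from acyclic methyl ketone/β-keto ester 15 by an intramolecular Knoevenagel-type aldol condensation (C5–C6). This is the only carbocycle-forming step, and it runs last, so there is no dearomatisation and no C3/C5 regiochemistry problem.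
2. Ketone 15 comes from hydroxy-ketone 9 by C3–C4 acylation with a tBuO2C-CH2-CO unit, then oxidation of the CH(OH)CH3 arm. That arm is a traceless stereochemical relay that becomes the C6 acetyl.
3. Hydroxy-ketone 9 comes from EtLi opening of quaternary Seebach dioxanone 7. Dioxanone 7 comes from sequential methylation and farnesylation of dioxanone 3, which is made from (R)-3-hydroxybutanoic acid and pivaldehyde.
4. Ring order: the temporary dioxanone ring is formed in Step 1 and opened in Step 4. The carbocycle is formed in Step 9.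

**Route**

**Step 1**
Reactants: 1 (R)-3-hydroxybutanoic acid; 2 pivaldehyde
Product: 3 (2R,6R)-2-tert-butyl-6-methyl-1,3-dioxan-4-one (cis)
Conditions: TsOH·H2O (cat.), pentane, reflux, Dean–Stark; recrystallise to remove the trans isomer
Reagents that add atoms: pivaldehyde, CC(C)(C)C=O
Why: Acetalisation (Seebach self-regeneration of stereocentres) places the carbinol stereocentre in a ring, and the cis-2,6 isomer is thermodynamically favoured.

**Step 2**
Reactants: 3; 4 iodomethane
Product: 5 (2R,5R,6R)-2-tert-butyl-5,6-dimethyl-1,3-dioxan-4-one (5,6-trans)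
Conditions: LDA, THF, −78 °C; then MeI, −78 → −40 °C
Reagents that add atoms: iodomethane, CI
Why: Diastereoselective enolate alkylation; the electrophile attacks anti to the pseudo-axial 6-Me, so Me ends up trans to 6-Me.

**Step 3**
Reactants: 5; 6 (2E,6E)-farnesyl bromide
Product: 7 (2R,5R,6R)-2-tert-butyl-5,6-dimethyl-5-[(2E,6E)-farnesyl]-1,3-dioxan-4-one
Conditions: LDA, THF/DMPU, −78 °C; then 6, −78 → −30 °C
Reagents that add atoms: (2E,6E)-farnesyl bromide, CC(C)=CCC/C(C)=C/CC/C(C)=C/CBr
Why: Diastereoselective enolate alkylation of the trisubstituted enolate. The same facial bias puts farnesyl trans to 6-Me and Me cis, setting the quaternary (R) centre, which becomes C1 of the target. The SN2 site is the primary allylic carbon, so E,E geometry is kept.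

**Step 4**
Reactants: 7; 8 ethyllithium
Product: 9 (4R,5R)-5-hydroxy-4-methyl-4-[(2E,6E)-farnesyl]hexan-3-one
Conditions: EtLi, THF, −78 °C; quench with AcOH at −78 °C; then PPTS, MeOH, rt
Reagents that add atoms: ethyllithium, CC[Li]
Why: Organolithium addition to the acylal carbonyl of the dioxanone, followed by collapse of the pivaldehyde acetal, gives the β-hydroxy ketone. The cold quench avoids β-alkoxide retro-aldol, which would racemise C1. The ethyl CH2 becomes C3 and its CH3 becomes the C3 methyl.

**Step 5**
Reactants: 9; 10 TESOTf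
Product: 11 triethylsilyl ether of 9
Conditions: TESOTf, 2,6-lutidine, CH2Cl2, −78 → 0 °C
Reagents that add atoms: triethylsilyl triflate, CC[Si](CC)(CC)OS(=O)(=O)C(F)(F)F
Why: Silylation blocks both O-acylation and retro-aldol in the next step.

**Step 6**
Reactants: 11; 12 mono-tert-butyl malonate (activated in situ as its imidazolide with CDI)
Product: 13 tert-butyl (6R,7R)-4,6-dimethyl-3,5-dioxo-6-[(2E,6E)-farnesyl]-7-(triethylsilyloxy)octanoate (C4 epimeric/enolised)
Conditions: LDA, THF, −78 °C; MgBr2·OEt2; then 12 + CDI, THF, rt (pre-formed imidazolide), −78 → 0 °C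
Reagents that add atoms: mono-tert-butyl malonate, CC(C)(C)OC(=O)CC(=O)O (delivers tBuO2C-CH2-C(=O)-)
Why: Claisen-type C-acylation of the ketone enolate. Only the ethyl CH2 can enolise, because the other α-carbon is quaternary, so C3–C4 forms regiospecifically and the product is trapped as its Mg chelate. C1 is untouched.

**Step 7**
Reactants: 13
Product: 14 tert-butyl (6R,7R)-7-hydroxy-4,6-dimethyl-3,5-dioxo-6-[(2E,6E)-farnesyl]octanoate
Conditions: HF·pyridine, pyridine/THF, 0 °C → rt
Reagents that add atoms: none
Why: Acidic fluoride desilylation leaves the tBu ester and the trienes intact and avoids basic retro-aldol.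

**Step 8**
Reactants: 14
Product: 15 tert-butyl (6R)-4,6-dimethyl-3,5,7-trioxo-6-[(2E,6E)-farnesyl]octanoate
Conditions: Dess–Martin periodinane, NaHCO3, CH2Cl2, 0 °C → rt
Reagents that add atoms: none
Why: Oxidation of the secondary alcohol to the methyl ketone. This erases the relay stereocentre, and C1 survives because it has no α-H.

**Step 9**
Reactants: 15
Product: 16 tert-butyl (3R)-6-hydroxy-2,3,5-trimethyl-4-oxo-3-[(2E,6E)-farnesyl]cyclohexa-1,5-diene-1-carboxylate
Conditions: piperidinium acetate (cat.), 4 Å MS, toluene, 60 °C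
Reagents that add atoms: none
Why: Proposed new method: the β-keto ester methylene (C5) adds intramolecularly to the neopentylic methyl ketone (C6) and E1cB dehydration gives the tetrasubstituted C5=C6 alkene. The closest known reaction is the biomimetic (Harris-type) aldol cyclisation of polyketide triketo esters to orsellinates, except that here C1 is quaternary, so the ring cannot aromatise and the push-pull dienone is the thermodynamic sink; the stereocentre is already set and is not involved.

**Step 10**
Reactants: 16
Product: 17 target acid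
Conditions: TFA, CH2Cl2 (1:9), anisole, 0 °C, 1 h
Reagents that add atoms: none
Why: Acidolysis of the tert-butyl ester (isobutylene loss) under mild, brief conditions that the farnesyl trienes tolerate; C1 is unaffected.

**Compound list**
1 | (R)-3-hydroxybutanoic acid | C[C@@H](O)CC(=O)O | starting material
2 | pivaldehyde | CC(C)(C)C=O | starting material
3 | (2R,6R)-2-tert-butyl-6-methyl-1,3-dioxan-4-one | C[C@@H]1CC(=O)O[C@@H](O1)C(C)(C)C | intermediate
4 | iodomethane | CI | starting material
5 | (2R,5R,6R)-2-tert-butyl-5,6-dimethyl-1,3-dioxan-4-one | C[C@@H]1[C@@H](C)C(=O)O[C@@H](O1)C(C)(C)C | intermediate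
6 | (2E,6E)-farnesyl bromide | CC(C)=CCC/C(C)=C/CC/C(C)=C/CBr | starting material
7 | (2R,5R,6R)-2-tert-butyl-5,6-dimethyl-5-[(2E,6E)-farnesyl]-1,3-dioxan-4-one | C[C@@H]1[C@@](C)(C/C=C(\C)CC/C=C(\C)CCC=C(C)C)C(=O)O[C@@H](O1)C(C)(C)C | intermediate
8 | ethyllithium | CC[Li] | starting material
9 | (4R,5R)-5-hydroxy-4-methyl-4-[(2E,6E)-farnesyl]hexan-3-one | CCC(=O)[C@](C)(C/C=C(\C)CC/C=C(\C)CCC=C(C)C)[C@@H](C)O | intermediate
10 | triethylsilyl triflate | CC[Si](CC)(CC)OS(=O)(=O)C(F)(F)F | starting material
11 | TES ether of 9 | CCC(=O)[C@](C)(C/C=C(\C)CC/C=C(\C)CCC=C(C)C)[C@@H](C)O[Si](CC)(CC)CC | intermediate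
12 | mono-tert-butyl malonate | CC(C)(C)OC(=O)CC(=O)O | starting material
13 | tert-butyl (6R,7R)-4,6-dimethyl-3,5-dioxo-6-farnesyl-7-(triethylsilyloxy)octanoate | CC(C(=O)CC(=O)OC(C)(C)C)C(=O)[C@](C)(C/C=C(\C)CC/C=C(\C)CCC=C(C)C)[C@@H](C)O[Si](CC)(CC)CC | intermediate
14 | tert-butyl (6R,7R)-7-hydroxy-4,6-dimethyl-3,5-dioxo-6-farnesyloctanoate | CC(C(=O)CC(=O)OC(C)(C)C)C(=O)[C@](C)(C/C=C(\C)CC/C=C(\C)CCC=C(C)C)[C@@H](C)O | intermediate
15 | tert-butyl (6R)-4,6-dimethyl-3,5,7-trioxo-6-farnesyloctanoate | CC(C(=O)CC(=O)OC(C)(C)C)C(=O)[C@](C)(C/C=C(\C)CC/C=C(\C)CCC=C(C)C)C(C)=O | intermediate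
16 | tert-butyl ester of 17 | CC(C)=CCC/C(C)=C/CC/C(C)=C/C[C@@]1(C)C(=O)C(C)=C(O)C(C(=O)OC(C)(C)C)=C1C | intermediate
17 | (3R)-6-hydroxy-2,3,5-trimethyl-4-oxo-3-[(2E,6E)-farnesyl]cyclohexa-1,5-diene-1-carboxylic acid (target) | CC(C)=CCC/C(C)=C/CC/C(C)=C/C[C@@]1(C)C(=O)C(C)=C(O)C(C(=O)O)=C1C | target

**Total steps:** 10. **Longest linear sequence:** 10 (all from 1).

**Three steps most likely to fail**
1. **Step 3 (farnesylation of the tertiary dioxanone enolate).** Risks are SN2′ attack, incomplete conversion, or a reversed or eroded facial bias at the second alkylation.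
   Fallback: drop the relay and use Pd/chiral-ligand asymmetric dearomative farnesylation of tert-butyl 2,4-dihydroxy-3,5,6-trimethylbenzoate, followed by Step 10.
2. **Step 6 (C-acylation with the malonyl imidazolide).** Ketene formation or O-acylation could compete.
   Fallback: open 7 to the hydroxy acid with LiOH, make the TES ether acid chloride, and acylate the 1,3-bis(silyl enol ether) of tert-butyl 3-oxopentanoate with TiCl4. This forms the C3–C4 bond by a different method.
3. **Step 9 (ring closure onto the hindered methyl ketone).** The aldol may be unfavourable or reversible, and retro-Claisen could occur.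
   Fallback: use a Lewis-acid Mukaiyama-type cyclisation of the silyl enol ether of 15 (TiCl4), then dehydrate the tertiary aldol with Burgess reagent or SOCl2/pyridine.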